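**Plan**

- Numbering as in drimanes: ring A = C1–C5/C10, ring B = C5–C10. C4 is the quaternary carbon with Me and the 4-methylpent-3-enyl chain; C9 carries CH2Ar (C11).
- Retrosynthetic cuts: C3–H back to C3–OH (helper oxygen); then C4–C5 and C9–C10 in one event, opening rings A and B to an acyclic epoxy triene; then C1–C2 (Wittig, then saturation) to a nerol-derived epoxy aldehyde and an allylic ylide; then aryl–C11 to a phenoxide and geranyl bromide.
- Forward order: arene–geranyl union, ω-oxidation, phosphonium salt; union with the epoxy aldehyde; one cationic cascade closes ring A, then ring B; the C3 oxygen is removed and both esters are cleaved in the last step.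
- Enabling feature: C4–C5 and C9–C10 of the trans-decalin are the two bonds that a chair–chair folded E,E-1,5-diene makes. C4 with its Me and prenyl-bearing chain is the tertiary carbon of 2,3-epoxynerol, so the oxirane marks the internal olefin as initiator and spares the terminal one.
- Stereochemistry: Katsuki–Sharpless epoxidation of nerol sets both oxirane carbons (C3, C4). Z geometry plus inversion at C4 puts the chain axial, cis to the C10 methyl. The E olefins and the chair–chair fold relay this to C5, C10 and C9; C3 is then erased.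

Key step: step 9

Remark: the disubstituted olefin made in the Wittig step is expected as an E/Z mixture and is saturated in the next step, so that one double bond is written without geometry; the coupled sulfone of one fallback is likewise a mixture of epimers at the sulfonyl carbon.

**Route**

Step 1
Reactants: 1 nerol ((2Z)-3,7-dimethylocta-2,6-dien-1-ol)
Product: 2 (2S,3R)-2,3-epoxynerol, [(2S,3R)-3-methyl-3-(4-methylpent-3-en-1-yl)oxiran-2-yl]methanol
Conditions: Ti(OiPr)4 (10 mol %), L-(+)-diethyl tartrate (14 mol %), t-BuOOH, 4 Å MS, CH2Cl2, −20 °C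
Reagents that add atoms: tert-butyl hydroperoxide CC(C)(C)OO
Why: Katsuki–Sharpless asymmetric epoxidation: the titanium tartrate complex binds the allylic hydroxyl and therefore epoxidises only the 2,3-olefin (the 6,7-olefin has no directing group), L-(+)-tartrate delivering oxygen to the face that sets both oxirane stereocentres as 2S,3R, while the Z geometry of nerol fixes the chain cis to C1.

Step 2
Reactants: 2 (2S,3R)-2,3-epoxynerol
Product: 3 (2R,3R)-3-methyl-3-(4-methylpent-3-en-1-yl)oxirane-2-carbaldehyde
Conditions: PhI(OAc)2, TEMPO (10 mol %), CH2Cl2, rt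
Reagents that add atoms: none
Why: TEMPO/oxoammonium oxidation of a primary alcohol with PhI(OAc)2 as terminal oxidant stops at the aldehyde and is non-basic, so the α,β-epoxy aldehyde is neither opened nor epimerised.

Step 3
Reactants: 4 methyl 4-hydroxybenzoate; 5 geranyl bromide ((2E)-1-bromo-3,7-dimethylocta-2,6-diene)
Product: 7 methyl 3-[(2E)-3,7-dimethylocta-2,6-dien-1-yl]-4-hydroxybenzoate, via sodium 4-(methoxycarbonyl)phenoxide 6 (not isolated)
Conditions: NaH, toluene, 0 °C to rt; then 5, rt to 40 °C
Reagents that add atoms: none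
Why: Ortho C-allylation of a phenoxide: in toluene the sodium phenoxide reacts as a tight ion pair, which should steer the primary allylic bromide to the ortho carbon (SN2, E geometry kept, the two ortho positions are equivalent) rather than to oxygen, and tautomerisation restores the phenol.

Step 4
Reactants: 7 methyl 3-[(2E)-3,7-dimethylocta-2,6-dien-1-yl]-4-hydroxybenzoate
Product: 8 methyl 4-(2,2-dimethylpropanoyloxy)-3-[(2E)-3,7-dimethylocta-2,6-dien-1-yl]benzoate
Conditions: t-BuCOCl, Et3N, DMAP (cat.), CH2Cl2, 0 °C to rt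
Reagents that add atoms: pivaloyl chloride CC(C)(C)C(=O)Cl
Why: DMAP-catalysed acylation of the phenol; the pivalate survives the base and ylide steps and makes the oxygen non-nucleophilic for step 9.

Step 5
Reactants: 8 methyl 4-(2,2-dimethylpropanoyloxy)-3-[(2E)-3,7-dimethylocta-2,6-dien-1-yl]benzoate
Product: 9 methyl 4-(2,2-dimethylpropanoyloxy)-3-[(2E,6E)-8-hydroxy-3,7-dimethylocta-2,6-dien-1-yl]benzoate
Conditions: SeO2 (30 mol %), t-BuOOH, salicylic acid (10 mol %), CH2Cl2, rt
Reagents that add atoms: tert-butyl hydroperoxide CC(C)(C)OO (net oxygen source); SeO2 O=[Se]=O (catalytic oxygen carrier)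
Why: Catalytic SeO2 allylic oxidation (ene reaction followed by [2,3]-sigmatropic shift, reoxidation by t-BuOOH), which should take the E-methyl of the terminal, most accessible trisubstituted olefin and give the E allylic alcohol.

Step 6
Reactants: 9 methyl 4-(2,2-dimethylpropanoyloxy)-3-[(2E,6E)-8-hydroxy-3,7-dimethylocta-2,6-dien-1-yl]benzoate
Product: 10 [(2E,6E)-8-[2-(2,2-dimethylpropanoyloxy)-5-(methoxycarbonyl)phenyl]-2,6-dimethylocta-2,6-dien-1-yl]triphenylphosphonium bromide
Conditions: Ph3P·HBr, MeCN, rt
Reagents that add atoms: triphenylphosphine hydrobromide [Br-].c1ccc(cc1)[PH+](c1ccccc1)c1ccccc1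
Why: Direct conversion of a primary allylic alcohol into the allylic phosphonium salt with Ph3P·HBr (protonation, loss of water, phosphine capture at the primary terminus), with the E olefin retained and no epoxide yet present.

Step 7
Reactants: 10 the phosphonium bromide; 3 (2R,3R)-3-methyl-3-(4-methylpent-3-en-1-yl)oxirane-2-carbaldehyde
Product: 12 methyl 4-(2,2-dimethylpropanoyloxy)-3-[(2E,6E)-3,7-dimethyl-9-[(2S,3R)-3-methyl-3-(4-methylpent-3-en-1-yl)oxiran-2-yl]nona-2,6,8-trien-1-yl]benzoate (8E/8Z mixture), via allylic phosphorus ylide 11 (not isolated)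
Conditions: KN(SiMe3)2, THF, −78 °C; then 3, −78 to 0 °C
Reagents that add atoms: none
Why: Wittig olefination of an α,β-epoxy aldehyde with a semi-stabilised allylic ylide; at −78 °C carbonyl addition should outrun base-induced opening of the epoxide, the oxirane stereocentres are not touched, and the geometry of the new olefin is irrelevant because step 8 removes it.

Step 8
Reactants: 12 the dienyl epoxide
Product: 13 methyl 4-(2,2-dimethylpropanoyloxy)-3-[(2E,6E)-3,7-dimethyl-9-[(2S,3R)-3-methyl-3-(4-methylpent-3-en-1-yl)oxiran-2-yl]nona-2,6-dien-1-yl]benzoate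
Conditions: 2-nitrobenzenesulfonylhydrazide, Et3N, CH2Cl2, rt
Reagents that add atoms: none
Why: Diimide reduction (concerted syn transfer of two hydrogens from HN=NH released from the sulfonylhydrazide): the 1,2-disubstituted, diene-conjugated olefin should react far faster than the three trisubstituted ones, and the neutral, metal-free conditions should spare the allylic epoxide and both esters.

Step 9
Reactants: 13 the (Z)-epoxy triene
Product: 14 3β-hydroxyjaspic acid methyl ester O-pivalate (trans-decalin with 10β-Me, 5α-H, 9β-CH2Ar, 7-ene, 4α-Me, axial 4β-(4-methylpent-3-enyl), equatorial 3β-OH; arene as methyl ester and aryl pivalate)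
Conditions: MeAlCl2 (3.5 equiv), CH2Cl2, −78 °C
Reagents that add atoms: none
Why: MeAlCl2 binds the epoxide oxygen and the C5=C10 π-bond opens the oxirane at its tertiary carbon C4 with inversion, the C10 cation so formed is taken anti by the C8=C9 π-bond, and the C8 cation loses the axial H-7 to the methylaluminium (as methane) to leave the 7-ene; the closest known reaction type is the Lewis-acid-promoted, epoxide-initiated cation–olefin polycyclisation of 2,3-oxidosqualene-like epoxy polyenes. Ring A closes 6-endo at the epoxide (both oxirane carbons become ring atoms) and 6-endo-trig at C5=C10, ring B closes 6-endo-trig at C8=C9, both through a chair–chair fold. C4 is set by backside attack on the Z epoxide (the chain cis to C2 becomes axial, on the face of the C10 methyl), C5 and C10 by anti addition to the E C5=C10 olefin (trans fusion), C9 by the E C8=C9 olefin in the chair (equatorial CH2Ar), and the absolute sense by the S oxirane carbon C3, whose oxygen ends as the equatorial 3β-alkoxide. The step needs opening at C4 and not C3 (tertiary versus secondary carbon), capture by the diene arm and not by the prenyl arm (the latter can reach the oxirane only through four- or five-membered endo closures and the C10 cation only syn through a strained bicyclo[3.3.1] bridge), and termination by loss of H-7 rather than by oxygen or arene (the phenol is an acyl ester and the ring carries the CO2Me group, so neither is nucleophilic, and MeAlCl2 scavenges the proton so that no acid re-enters the olefins).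

Step 10
Reactants: 14 3β-hydroxyjaspic acid methyl ester O-pivalate
Product: 15 3-oxojaspic acid methyl ester O-pivalate
Conditions: Dess–Martin periodinane, CH2Cl2, rt
Reagents that add atoms: none
Why: Dess–Martin oxidation of the hindered equatorial secondary alcohol to the ketone under neutral conditions; the neighbouring C4 is quaternary, so nothing can epimerise.

Step 11
Reactants: 15 3-oxojaspic acid methyl ester O-pivalate
Product: 18 jaspic acid, via 3-oxojaspic acid dipotassium salt 16 (not isolated), via C3 hydrazone dipotassium salt 17 (not isolated)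
Conditions: KOH, diethylene glycol, H2O, 120 °C; then N2H4·H2O, 130 to 200 °C; then aq. HCl
Reagents that add atoms: potassium hydroxide [K+].[OH-]
Why: Saponification of both esters followed by Wolff–Kishner reduction in the Huang-Minlon manner: the hydrazone of the C3 ketone loses N2 under hot KOH to leave CH2, while the isolated trisubstituted olefins, the phenoxide and the carboxylate are inert, no stereocentre is touched, and acidification gives the target.

**Compound list**

1 | nerol | CC(C)=CCC/C(C)=C\CO | starting material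
2 | (2S,3R)-2,3-epoxynerol | CC(C)=CCC[C@@]1(C)O[C@H]1CO | intermediate
3 | (2R,3R)-3-methyl-3-(4-methylpent-3-en-1-yl)oxirane-2-carbaldehyde | CC(C)=CCC[C@@]1(C)O[C@H]1C=O | intermediate
4 | methyl 4-hydroxybenzoate | COC(=O)c1ccc(O)cc1 | starting material
5 | geranyl bromide | CC(C)=CCC/C(C)=C/CBr | starting material
6 | sodium 4-(methoxycarbonyl)phenoxide | COC(=O)c1ccc([O-])cc1.[Na+] | intermediate
7 | methyl 3-[(2E)-3,7-dimethylocta-2,6-dien-1-yl]-4-hydroxybenzoate | COC(=O)c1ccc(O)c(C/C=C(\C)CCC=C(C)C)c1 | intermediate
8 | methyl 4-(2,2-dimethylpropanoyloxy)-3-[(2E)-3,7-dimethylocta-2,6-dien-1-yl]benzoate | COC(=O)c1ccc(OC(=O)C(C)(C)C)c(C/C=C(\C)CCC=C(C)C)c1 | intermediate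
9 | methyl 4-(2,2-dimethylpropanoyloxy)-3-[(2E,6E)-8-hydroxy-3,7-dimethylocta-2,6-dien-1-yl]benzoate | COC(=O)c1ccc(OC(=O)C(C)(C)C)c(C/C=C(\C)CC/C=C(\C)CO)c1 | intermediate
10 | [(2E,6E)-8-[2-(2,2-dimethylpropanoyloxy)-5-(methoxycarbonyl)phenyl]-2,6-dimethylocta-2,6-dien-1-yl]triphenylphosphonium bromide | COC(=O)c1ccc(OC(=O)C(C)(C)C)c(C/C=C(\C)CC/C=C(\C)C[P+](c2ccccc2)(c2ccccc2)c2ccccc2)c1.[Br-] | intermediate
11 | allylic phosphorus ylide of 10 | COC(=O)c1ccc(OC(=O)C(C)(C)C)c(C/C=C(\C)CC/C=C(\C)C=P(c2ccccc2)(c2ccccc2)c2ccccc2)c1 | intermediate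
12 | methyl 4-(2,2-dimethylpropanoyloxy)-3-[(2E,6E)-3,7-dimethyl-9-[(2S,3R)-3-methyl-3-(4-methylpent-3-en-1-yl)oxiran-2-yl]nona-2,6,8-trien-1-yl]benzoate (8E/8Z mixture) | COC(=O)c1ccc(OC(=O)C(C)(C)C)c(C/C=C(\C)CC/C=C(\C)C=C[C@@H]2O[C@]2(C)CCC=C(C)C)c1 | intermediate
13 | methyl 4-(2,2-dimethylpropanoyloxy)-3-[(2E,6E)-3,7-dimethyl-9-[(2S,3R)-3-methyl-3-(4-methylpent-3-en-1-yl)oxiran-2-yl]nona-2,6-dien-1-yl]benzoate | COC(=O)c1ccc(OC(=O)C(C)(C)C)c(C/C=C(\C)CC/C=C(\C)CC[C@@H]2O[C@]2(C)CCC=C(C)C)c1 | intermediate
14 | 3β-hydroxyjaspic acid methyl ester O-pivalate | CC(C)=CCC[C@@]1(C)[C@@H](O)CC[C@]2(C)[C@@H](Cc3cc(C(=O)OC)ccc3OC(=O)C(C)(C)C)C(C)=CC[C@@H]12 | intermediate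
15 | 3-oxojaspic acid methyl ester O-pivalate | CC(C)=CCC[C@@]1(C)C(=O)CC[C@]2(C)[C@@H](Cc3cc(C(=O)OC)ccc3OC(=O)C(C)(C)C)C(C)=CC[C@@H]12 | intermediate
16 | 3-oxojaspic acid dipotassium salt | CC(C)=CCC[C@@]1(C)C(=O)CC[C@]2(C)[C@@H](Cc3cc(C(=O)[O-])ccc3[O-])C(C)=CC[C@@H]12.[K+].[K+] | intermediate
17 | C3 hydrazone of 3-oxojaspic acid, dipotassium salt | CC(C)=CCC[C@@]1(C)C(=NN)CC[C@]2(C)[C@@H](Cc3cc(C(=O)[O-])ccc3[O-])C(C)=CC[C@@H]12.[K+].[K+] | intermediate
18 | jaspic acid | CC(C)=CCC[C@@]1(C)CCC[C@]2(C)[C@@H](Cc3cc(C(=O)O)ccc3O)C(C)=CC[C@@H]12 | target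

**Step count**

Total: 11 steps. Longest linear sequence: 9 steps (steps 3 to 11); the epoxide branch (steps 1 and 2) joins at step 7.

**Steps most likely to fail**

Step 9. The deprotonation that ends the cascade may lose regiocontrol, giving the exocyclic 8(12)-olefin beside the 7-ene, and part of the material may leave the cascade after ring A. The fallback settles the position of the ring B olefin in a separate step instead of in the cascade. It sets out from 13: the cyclisation is run for skeleton and stereocentres only, and the exocyclic isomer formed with or instead of 14, the 3β-hydroxy 8(12)-ene F1, is carried on. F1 is then isomerised into the ring by metal-hydride/π-allyl isomerisation (RhCl3·3H2O cat., EtOH, 80 °C), which should move the 1,1-disubstituted olefin toward the unhindered C7 and not toward the hindered tertiary C9. The sequence comes back to the route at 14.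

Step 8. Hydrogen may be transferred to one of the three trisubstituted olefins before the disubstituted one is consumed, or the allylic epoxide may open while it is still conjugated. The fallback makes the C1–C2 bond by sp3–sp3 alkylation, so that no extra olefin has to be reduced. It sets out from 9 and 2. From 9, Appel bromination (CBr4, PPh3, CH2Cl2, 0 °C) should give the allylic bromide F2, and PhSO2Na in DMF the allylic phenyl sulfone F3. From 2, Tf2O and 2,6-lutidine (CH2Cl2, −78 °C) should give the epoxy triflate F4, used at once. The anion of F3 (KN(SiMe3)2, THF, −78 °C) is alkylated with F4 to the coupled sulfone F5. Buffered reductive desulfonylation (Na(Hg), Na2HPO4, MeOH–THF, −20 °C, kept cold to limit allylic transposition) comes back to the route at 13.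

Step 11. Hydrazone formation at the hindered C3 ketone next to the quaternary C4 may stall, or the 4-hydroxybenzoate may decarboxylate at 200 °C. The fallback is radical deoxygenation of the alcohol (Barton–McCombie) instead of carbonyl reduction. It sets out from 14: 1,1'-thiocarbonyldiimidazole (DMAP, toluene, 80 °C) should give the imidazolyl thiocarbonate F6. Bu3SnH at high concentration with (PhSe)2 (cat.) and AIBN (toluene, 110 °C), so that hydrogen transfer outruns 5-exo closure of the C3 radical onto the side-chain olefin, should give the 3-deoxy diester F7. Saponification (KOH, MeOH–H2O, 65 °C; then aq. HCl) comes back to the route at 18.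

**Further compounds**

F1 | step 9 | 3β-hydroxy 8(12)-ene (exocyclic methylene) isomer of 14 | CC(C)=CCC[C@@]1(C)[C@@H](O)CC[C@]2(C)[C@@H](Cc3cc(C(=O)OC)ccc3OC(=O)C(C)(C)C)C(=C)CC[C@@H]12
F2 | step 8 | methyl 3-[(2E,6E)-8-bromo-3,7-dimethylocta-2,6-dien-1-yl]-4-(2,2-dimethylpropanoyloxy)benzoate | COC(=O)c1ccc(OC(=O)C(C)(C)C)c(C/C=C(\C)CC/C=C(\C)CBr)c1
F3 | step 8 | methyl 4-(2,2-dimethylpropanoyloxy)-3-[(2E,6E)-3,7-dimethyl-8-(phenylsulfonyl)octa-2,6-dien-1-yl]benzoate | COC(=O)c1ccc(OC(=O)C(C)(C)C)c(C/C=C(\C)CC/C=C(\C)CS(=O)(=O)c2ccccc2)c1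
F4 | step 8 | [(2S,3R)-3-methyl-3-(4-methylpent-3-en-1-yl)oxiran-2-yl]methyl trifluoromethanesulfonate | CC(C)=CCC[C@@]1(C)O[C@H]1COS(=O)(=O)C(F)(F)F
F5 | step 8 | methyl 4-(2,2-dimethylpropanoyloxy)-3-[(2E,6E)-3,7-dimethyl-9-[(2S,3R)-3-methyl-3-(4-methylpent-3-en-1-yl)oxiran-2-yl]-8-(phenylsulfonyl)nona-2,6-dien-1-yl]benzoate (both C8 epimers) | COC(=O)c1ccc(OC(=O)C(C)(C)C)c(C/C=C(\C)CC/C=C(\C)C(C[C@@H]2O[C@]2(C)CCC=C(C)C)S(=O)(=O)c2ccccc2)c1
F6 | step 11 | O-(imidazol-1-ylthiocarbonyl) derivative of 14 at the 3β-oxygen | CC(C)=CCC[C@@]1(C)[C@@H](OC(=S)n4ccnc4)CC[C@]2(C)[C@@H](Cc3cc(C(=O)OC)ccc3OC(=O)C(C)(C)C)C(C)=CC[C@@H]12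
F7 | step 11 | jaspic acid methyl ester O-pivalate | CC(C)=CCC[C@@]1(C)CCC[C@]2(C)[C@@H](Cc3cc(C(=O)OC)ccc3OC(=O)C(C)(C)C)C(C)=CC[C@@H]12
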